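The α-methylene-γ-butyrolactone is cut between its carbonyl carbon (C12) and the α-carbon bearing the exocyclic methylene (C11). C11=C13H2 then is an ethynyl group on ring-fusion carbon C7, and C12 is carbon monoxide. In the last step palladium builds an alkoxycarbonyl group on the free C8 hydroxyl of a cis-2-ethynylcyclohept-3-enol that already carries the acetate and the angelate. Its addition across the alkyne closes the five-membered lactone ring, creates the exocyclic methylene and keeps the cis ring fusion. The cycloheptene is made from cyclohepta-1,3-diene by hydroxyl-directed conjugate alkynylation, catalytic methyl addition–aldol and enol triflate methylation.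

Key step: step 13

Remark on numbering: all intermediates use the skeleton numbering of the target. Ring carbons are C1, C5, C6, C7, C8, C9, C10; C15 is the methyl on C5 and C14 the methyl on C10; the side chain C2–C4 sits on C1; C11 (on C7) and C13 are the ethynyl carbons; C12 is the lactone carbonyl.

Assumptions: compounds 1, 7, 11 and 19 are commercial. The pseudoenantiomer of the cinchona base (step 1) is the one that gives the 4R alcohol. The (R,S,S) phosphoramidite (step 5) is chosen by analogy with unsubstituted cycloalkenones, where its enantiomer gives (S)-3-alkyl ketones.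

Step 1
Reactants: 1 cyclohepta-1,3-diene
Product: 3 (4R)-4-hydroxycyclohept-2-en-1-one, via endoperoxide 2 (not isolated)
Conditions: O2, hν, tetraphenylporphyrin (cat.), CH2Cl2, 0 °C; then O-acetyl 6'-hydroxycinchona base (10 mol%), CH2Cl2, rt
Reagents that add atoms: dioxygen O=O
Why: Singlet-oxygen [4+2] cycloaddition gives the meso endoperoxide, and an enantioselective Kornblum–DeLaMare rearrangement, in which the chiral amine removes one of the two enantiotopic bridgehead O–C–H protons, should give the 4R hydroxy enone that supplies the C8 stereocenter.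

Step 2
Reactants: 3 (4R)-4-hydroxycyclohept-2-en-1-one
Product: 6 (4R)-4-hydroxycyclohepta-2,6-dien-1-one, via bis-silyl dienol ether 4 (not isolated), via silyloxy dienone 5 (not isolated)
Conditions: LDA (2.2 equiv), Me3SiCl (2.5 equiv), THF, −78 °C; then Pd(OAc)2 (1.1 equiv), MeCN, rt; then citric acid, MeOH, 0 °C
Reagents that add atoms: none
Why: Deprotonation of the hydroxyl and of the α' carbon C1 followed by silylation gives the cross-conjugated silyl dienol ether, whose Saegusa–Ito oxidation introduces the C1=C10 double bond regiospecifically, and mildly acidic methanolysis frees the hydroxyl without the base that would eliminate water toward tropone.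

Step 3
Reactants: 6 (4R)-4-hydroxycyclohepta-2,6-dien-1-one; 7 trimethylsilylacetylene
Product: 9 (5R,6R)-5-hydroxy-6-[(trimethylsilyl)ethynyl]cyclohept-2-en-1-one (hydroxyl cis to alkynyl), via aluminium alkoxide 8 (not isolated)
Conditions: 7, n-BuLi, then Me2AlCl, toluene/hexane, 0 °C (3 equiv of Me2AlC≡CSiMe3); then 6, −30 → 0 °C; aq. Rochelle salt
Reagents that add atoms: dimethyl[(trimethylsilyl)ethynyl]alane (made in the flask from 7) C[Al](C)C#C[Si](C)(C)C
Why: In this hydroxyl-directed conjugate addition of an alkynylalane the C8 aluminium alkoxide hands its alkynyl ligand to the neighbouring β-carbon C7 from its own face, so C7 is set cis to the C8 oxygen and only the hydroxyl-bearing enone reacts, because s-trans cyclic enones do not accept alkynylalanes without such delivery.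

Step 4
Reactants: 9 (5R,6R)-5-hydroxy-6-[(trimethylsilyl)ethynyl]cyclohept-2-en-1-one
Product: 10 (5R,6R)-5-[(tert-butyldimethylsilyl)oxy]-6-[(trimethylsilyl)ethynyl]cyclohept-2-en-1-one
Conditions: t-BuMe2SiCl, imidazole, DMF, rt
Reagents that add atoms: tert-butyldimethylsilyl chloride CC(C)(C)[Si](C)(C)Cl
Why: Silyl ether formation masks the C8 hydroxyl for the enolate and Grignard steps and keeps it distinguishable from the C2 hydroxyl made next.

Step 5
Reactants: 10 (5R,6R)-5-[(tert-butyldimethylsilyl)oxy]-6-[(trimethylsilyl)ethynyl]cyclohept-2-en-1-one; 11 3-[(tert-butyldimethylsilyl)oxy]propanal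
Product: 13 (2R,3R,5R,6R)-5-[(tert-butyldimethylsilyl)oxy]-2-{(1R)-3-[(tert-butyldimethylsilyl)oxy]-1-hydroxypropyl}-3-methyl-6-[(trimethylsilyl)ethynyl]cycloheptan-1-one, via methylzinc enolate 12 (not isolated)
Conditions: Me2Zn (1.5 equiv), Cu(OTf)2 (2 mol%), (R,S,S)-binaphthyl bis(1-phenylethyl)phosphoramidite (4 mol%), toluene, −30 °C; then 11, −30 → 0 °C
Reagents that add atoms: dimethylzinc C[Zn]C
Why: In this copper-catalysed enantioselective conjugate addition with aldol trapping of the zinc enolate, the ligand-controlled methyl transfer sets C10 (methyl trans to the C8 silyloxy group), the aldehyde enters at C1 anti to the new methyl group, and the ring (E)-enolate reacting through a closed chair transition state should favour the anti aldol, which is the C2 epimer of the target and is inverted in step 11.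

Step 6
Reactants: 13 aldol ketone
Product: 14 (2R,3R,5R,6R)-5-[(tert-butyldimethylsilyl)oxy]-2-{(1R)-3-[(tert-butyldimethylsilyl)oxy]-1-[(triethylsilyl)oxy]propyl}-3-methyl-6-[(trimethylsilyl)ethynyl]cycloheptan-1-one
Conditions: Et3SiOTf, 2,6-lutidine, CH2Cl2, −78 °C
Reagents that add atoms: triethylsilyl trifluoromethanesulfonate CC[Si](CC)(CC)OS(=O)(=O)C(F)(F)F
Why: Low-temperature silylation with a silyl triflate and a hindered base protects the β-hydroxy ketone without retro-aldol cleavage and masks O2 for the enolisation.

Step 7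
Reactants: 14 triethylsilyl ether ketone
Product: 15 C5=C6 enol trifluoromethanesulfonate of 14 (skeleton descriptors 1R,2R,7R,8R,10R)
Conditions: KHMDS, THF, −78 °C; PhNTf2, −78 → −20 °C
Reagents that add atoms: N-phenylbis(trifluoromethanesulfonimide) O=S(=O)(N(c1ccccc1)S(=O)(=O)C(F)(F)F)C(F)(F)F
Why: Kinetic deprotonation takes the unhindered C6 methylene and not the fully substituted C1 methine, and O-sulfonylation of the potassium enolate (enol triflate formation) fixes the double bond between C5 and C6.

Step 8
Reactants: 15 enol triflate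
Product: 16 (1S,2R,7R,8R,10R)-5,10-dimethylcyclohept-5-ene carrying the C2-triethylsilyloxy/C4-tert-butyldimethylsilyloxy side chain on C1, the trimethylsilylethynyl group on C7 and the tert-butyldimethylsilyloxy group on C8
Conditions: MeMgBr (1.5 equiv), Fe(acac)3 (5 mol%), THF/NMP, −30 → 0 °C
Reagents that add atoms: methylmagnesium bromide C[Mg]Br
Why: Iron-catalysed cross-coupling of the alkenyl triflate with the methyl Grignard reagent installs the C15 methyl on C5 under conditions that spare silyl ethers and the silylalkyne (the C1 descriptor changes to S only through the priority rules).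

Step 9
Reactants: 16 tris-silyl ether
Product: 17 (1S,2R,7R,8R,10R)-diol with free C2 and C4 hydroxyls (C8 silyl ether and alkynylsilane kept)
Conditions: camphorsulfonic acid (10 mol%), MeOH/CH2Cl2 (1:1), 0 °C
Reagents that add atoms: none
Why: Acid-catalysed methanolysis (selective desilylation) removes the triethylsilyl ether and the primary tert-butyldimethylsilyl ether much faster than the hindered secondary C8 silyl ether and does not touch the alkyne C–Si bond.

Step 10
Reactants: 17 diol
Product: 18 (1S,2R,7R,8R,10R)-C4 acetate with free C2 hydroxyl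
Conditions: Ac2O (1.1 equiv), pyridine, CH2Cl2, −20 → 0 °C
Reagents that add atoms: acetic anhydride CC(=O)OC(C)=O
Why: Acylation with a slight excess of anhydride at low temperature is selective for the primary C4 hydroxyl over the branched secondary C2 hydroxyl (selective esterification).

Step 11
Reactants: 18 C4 acetate; 19 angelic acid
Product: 20 (1S,2S,7R,8R,10R)-C2 angelate C4 acetate (C8 silyl ether and alkynylsilane kept)
Conditions: 19 (2 equiv), PPh3, DIAD, toluene, 0 °C → rt
Reagents that add atoms: none
Why: In the Mitsunobu esterification the angelate anion displaces the C2 alkoxyphosphonium by SN2 with inversion (2R to 2S), and because the acid is never activated at its acyl carbon the Z geometry of the angelate should be kept.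

Step 12
Reactants: 20 silyl-protected angelate
Product: 21 (1S,2S,7R,8R,10R)-cis-7-ethynyl-8-hydroxy cycloheptene with C2 angelate and C4 acetate
Conditions: Bu4NF (3 equiv), AcOH (3 equiv), THF, 0 °C → rt
Reagents that add atoms: none
Why: Fluoride cleaves the alkynyl C–Si bond and the C8 silyl ether (desilylation), and the acetic acid buffer keeps the medium from isomerising the skipped enyne or moving the esters.

Step 13
Reactants: 21 cis-7-ethynyl-8-hydroxy cycloheptene
Product: 24 target CNP0163960.1 (1S,2S,7R,8R,10R), via alkoxycarbonylpalladium chloride 22 (not isolated), via alkenylpalladium chloride 23 (not isolated)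
Conditions: PdCl2 (5 mol%), PPh3 (10 mol%), SnCl2 (5 mol%), CO (7 atm), MeCN, 75 °C
Reagents that add atoms: carbon monoxide [C-]#[O+]
Why: Divalent palladium, CO and the C8 hydroxyl give the alkoxycarbonylpalladium species 22, whose Pd–C12 bond adds syn across the C11≡C13 triple bond, forming the C11–C12 bond and closing the lactone ring; protonolysis of the C13–Pd bond of 23 by the HCl released in the first stage frees the exocyclic methylene and returns divalent palladium. The closest known reaction type is the PdCl2/SnCl2/phosphine-catalysed cyclocarbonylation of 2-ethynylcycloalkanols to ring-fused α-methylene-γ-butyrolactones. The ring closes in the 5-exo-dig mode, the acyl carbon attacking the internal alkyne carbon C11. No stereocenter is created: the cis ring fusion is inherited from the cis C7 ethynyl/C8 hydroxyl pair of step 3, and the syn addition only fixes the transient alkenylpalladium geometry. The step needs chemoselectivity for the single free hydroxyl and the terminal alkyne over the two esters and the trisubstituted C5=C6 alkene, and exo over endo closure; only O8 can reach the alkyne through a five-membered ring, carboxylic esters do not enter the cycle, and the endo closure onto terminal C13 would need a more strained six-membered ring.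

Compound list
1 | cyclohepta-1,3-diene | C1=CC=CCCC1 | starting material
2 | cis-6,7-dioxabicyclo[3.2.2]non-8-ene (meso endoperoxide) | O1O[C@H]2CCC[C@@H]1C=C2 | intermediate (not isolated)
3 | (4R)-4-hydroxycyclohept-2-en-1-one | O[C@@H]1CCCC(=O)C=C1 | intermediate
4 | (5R)-2,5-bis(trimethylsilyloxy)cyclohepta-1,3-diene | C[Si](C)(C)O[C@@H]1CCC=C(O[Si](C)(C)C)C=C1 | intermediate (not isolated)
5 | (4R)-4-(trimethylsilyloxy)cyclohepta-2,6-dien-1-one | C[Si](C)(C)O[C@@H]1CC=CC(=O)C=C1 | intermediate (not isolated)
6 | (4R)-4-hydroxycyclohepta-2,6-dien-1-one | O[C@@H]1CC=CC(=O)C=C1 | intermediate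
7 | trimethylsilylacetylene | C#C[Si](C)(C)C | starting material
8 | methyl[(trimethylsilyl)ethynyl]aluminium alkoxide of 6 | C[Al](C#C[Si](C)(C)C)O[C@@H]1CC=CC(=O)C=C1 | intermediate (not isolated)
9 | (5R,6R)-5-hydroxy-6-[(trimethylsilyl)ethynyl]cyclohept-2-en-1-one | O[C@@H]1CC=CC(=O)C[C@@H]1C#C[Si](C)(C)C | intermediate
10 | (5R,6R)-5-[(tert-butyldimethylsilyl)oxy]-6-[(trimethylsilyl)ethynyl]cyclohept-2-en-1-one | CC(C)(C)[Si](C)(C)O[C@@H]1CC=CC(=O)C[C@@H]1C#C[Si](C)(C)C | intermediate
11 | 3-[(tert-butyldimethylsilyl)oxy]propanal | O=CCCO[Si](C)(C)C(C)(C)C | starting material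
12 | methylzinc enolate (C1=C5–O–ZnMe) formed by methyl addition to 10 (7R,8R,10R) | CC(C)(C)[Si](C)(C)O[C@@H]1C[C@@H](C)C=C(O[Zn]C)C[C@@H]1C#C[Si](C)(C)C | intermediate (not isolated)
13 | (2R,3R,5R,6R)-5-[(tert-butyldimethylsilyl)oxy]-2-{(1R)-3-[(tert-butyldimethylsilyl)oxy]-1-hydroxypropyl}-3-methyl-6-[(trimethylsilyl)ethynyl]cycloheptan-1-one | CC(C)(C)[Si](C)(C)O[C@@H]1C[C@@H](C)[C@H]([C@@H](CCO[Si](C)(C)C(C)(C)C)O)C(=O)C[C@@H]1C#C[Si](C)(C)C | intermediate
14 | C2-O-triethylsilyl ether of 13 | CC(C)(C)[Si](C)(C)O[C@@H]1C[C@@H](C)[C@H]([C@@H](CCO[Si](C)(C)C(C)(C)C)O[Si](CC)(CC)CC)C(=O)C[C@@H]1C#C[Si](C)(C)C | intermediate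
15 | C5=C6 enol trifluoromethanesulfonate of 14 | CC(C)(C)[Si](C)(C)O[C@@H]1C[C@@H](C)[C@H]([C@@H](CCO[Si](C)(C)C(C)(C)C)O[Si](CC)(CC)CC)C(OS(=O)(=O)C(F)(F)F)=C[C@@H]1C#C[Si](C)(C)C | intermediate
16 | (1S,2R,7R,8R,10R)-5-methyl cycloheptene, tris-silyl ether, alkynylsilane | CC(C)(C)[Si](C)(C)O[C@@H]1C[C@@H](C)[C@H]([C@@H](CCO[Si](C)(C)C(C)(C)C)O[Si](CC)(CC)CC)C(C)=C[C@@H]1C#C[Si](C)(C)C | intermediate
17 | (1S,2R,7R,8R,10R)-C2,C4-diol, C8 silyl ether | CC(C)(C)[Si](C)(C)O[C@@H]1C[C@@H](C)[C@H]([C@@H](CCO)O)C(C)=C[C@@H]1C#C[Si](C)(C)C | intermediate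
18 | (1S,2R,7R,8R,10R)-C4 acetate, free C2 hydroxyl | CC(C)(C)[Si](C)(C)O[C@@H]1C[C@@H](C)[C@H]([C@@H](CCOC(C)=O)O)C(C)=C[C@@H]1C#C[Si](C)(C)C | intermediate
19 | angelic acid, (Z)-2-methylbut-2-enoic acid | C/C=C(/C)C(=O)O | starting material
20 | (1S,2S,7R,8R,10R)-C2 angelate, C4 acetate, C8 silyl ether, alkynylsilane | CC(C)(C)[Si](C)(C)O[C@@H]1C[C@@H](C)[C@H]([C@H](CCOC(C)=O)OC(=O)/C(C)=C\C)C(C)=C[C@@H]1C#C[Si](C)(C)C | intermediate
21 | (1S,2S,7R,8R,10R)-cis-7-ethynyl-8-hydroxy cycloheptene, C2 angelate, C4 acetate | O[C@@H]1C[C@@H](C)[C@H]([C@H](CCOC(C)=O)OC(=O)/C(C)=C\C)C(C)=C[C@@H]1C#C | intermediate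
22 | C8-alkoxycarbonylpalladium chloride of 21 (divalent palladium, phosphine ligands omitted) | Cl[Pd]C(=O)O[C@@H]1C[C@@H](C)[C@H]([C@H](CCOC(C)=O)OC(=O)/C(C)=C\C)C(C)=C[C@@H]1C#C | intermediate (not isolated)
23 | lactone alkenylpalladium chloride, palladium on C13 cis to C12 (divalent palladium, phosphine ligands omitted) | Cl[Pd]/C=C1\C(=O)O[C@@H]2C[C@@H](C)[C@H]([C@H](CCOC(C)=O)OC(=O)/C(C)=C\C)C(C)=C[C@H]12 | intermediate (not isolated)
24 | CNP0163960.1, cis-fused α-methylene-γ-butyrolactone (1S,2S,7R,8R,10R) | C=C1C(=O)O[C@@H]2C[C@@H](C)[C@H]([C@H](CCOC(C)=O)OC(=O)/C(C)=C\C)C(C)=C[C@H]12 | target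

Total step count: 13. Longest linear sequence: 13 steps, from cyclohepta-1,3-diene.

Steps most likely to fail

Step 3. The γ-hydroxy dienone 6 may be lost by elimination of the C8 oxygen across C8–C9 (tropone formation), or the alane may add to the cross-conjugated carbonyl, before the alkoxide-bound alkynyl group is transferred. The fallback sets out from 3 and keeps the second double bond masked during the alkynylation. The dianion of 3 (LDA, 2.2 equiv, THF, −78 °C) is selenenylated at C1 with PhSeCl to give (4R)-4-hydroxy-7-(phenylselanyl)cyclohept-2-en-1-one F1 (either epimer at the selenium-bearing carbon). The directed alkynylation with Me2AlC≡CSiMe3 is then run on this plain γ-hydroxy enone and should give (5R,6R)-5-hydroxy-2-(phenylselanyl)-6-[(trimethylsilyl)ethynyl]cycloheptan-1-one F2. Oxidation with H2O2/pyridine in CH2Cl2 at 0 °C and syn elimination of the selenoxide toward C10 unveil the enone, and the route is rejoined at 9.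

Step 5. The chiral copper catalyst may work against the bias of the C7/C8 substituents, giving poor facial selectivity at C10, and the zinc enolate aldol may show little preference at C2. The fallback sets out from 10 and separates the two bond formations under substrate control. Me2CuLi with Me3SiCl (THF, −78 °C) should add methyl anti to the C8 silyloxy group and give the (7R,8R,10R)-trimethylsilyl enol ether F3. MeLi (THF, 0 °C) regenerates the regiodefined lithium enolate, which is added to aldehyde 11 at −78 °C with short contact time (kinetic anti aldol through the closed transition state). The route is rejoined at 13.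

Step 11. Displacement at the branched C2 alkoxyphosphonium may be slow, so that elimination toward C1 or esterification with retention competes. The fallback sets out from 18. Dess–Martin oxidation gives the (1S,7R,8R,10R)-C2 ketone F4. Corey–Bakshi–Shibata reduction with the (R)-oxazaborolidine and catecholborane (reagent control) should give the (1S,2S,7R,8R,10R)-alcohol F5. Yamaguchi esterification with 19 (2,4,6-trichlorobenzoyl chloride, Et3N, then DMAP, toluene) then gives the angelate with retention, and the route is rejoined at 20.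

Further compounds
F1 | step 3 | (4R)-4-hydroxy-7-(phenylselanyl)cyclohept-2-en-1-one | O[C@@H]1CCC([Se]c2ccccc2)C(=O)C=C1
F2 | step 3 | (5R,6R)-5-hydroxy-2-(phenylselanyl)-6-[(trimethylsilyl)ethynyl]cycloheptan-1-one | O[C@@H]1CCC([Se]c2ccccc2)C(=O)C[C@@H]1C#C[Si](C)(C)C
F3 | step 5 | (7R,8R,10R)-trimethylsilyl enol ether (C1=C5–OSiMe3) of the 10-methyl ketone | CC(C)(C)[Si](C)(C)O[C@@H]1C[C@@H](C)C=C(O[Si](C)(C)C)C[C@@H]1C#C[Si](C)(C)C
F4 | step 11 | (1S,7R,8R,10R)-C2 ketone, C4 acetate | CC(C)(C)[Si](C)(C)O[C@@H]1C[C@@H](C)[C@H](C(=O)CCOC(C)=O)C(C)=C[C@@H]1C#C[Si](C)(C)C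
F5 | step 11 | (1S,2S,7R,8R,10R)-C2 alcohol, C4 acetate | CC(C)(C)[Si](C)(C)O[C@@H]1C[C@@H](C)[C@H]([C@H](CCOC(C)=O)O)C(C)=C[C@@H]1C#C[Si](C)(C)C
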